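## The problem

The target 27 is a flavonol: a 3-hydroxy-4H-chromen-4-one (ring C) fused to a benzene ring A and carrying at C2 a 4-methoxyphenyl ring B with a 4-hydroxy-3-methylbutyl chain ortho to the methoxy group. Ring A is the hard part. It bears O1 at C8a, the acyl carbon at C4a, methoxy groups at C5 and C6, a free hydroxyl at C7 and hydrogen only at C8. Electrophilic substitution of a trioxygenated benzene reaches this pattern only with regiochemical ambiguity, and selective dealkylation cannot repair it later, because Lewis acids strike the C5 methyl ether peri to the C4 carbonyl first. The single stereocentre, C3 of the side chain, is (S) by CIP analysis of the SMILES. It lies far from the achiral core, can neither be induced by it nor direct anything, and so must come from the chiral pool and be kept from enolisation. The bond from ring B to the chain is an unactivated sp2–sp3 bond. The 3-hydroxypyranone is cleaved by alkali in air, so the C3 hydroxyl should come late, and the masks on the C7 phenol and the primary alcohol must leave without Lewis acid, base or oxidant. The feature that opens the key step is the match between ring A and a squaric ester: C5 and C6 carry neighbouring methoxy groups like the two enol-ether carbons of the ester, C8a–O and C6–O are para like the carbonyl and the quaternary C4 of a 4-alkoxycyclobutenone, and C8 is the one ring CH, as needed for a vinyl terminus closing onto a ketene.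

## Retrosynthesis

**Protecting groups and the C3–O bond.** From 27 the two oxygen–protecting-group bonds are cut first: a tert-butyl ether on O7 and a TBS ether on the chain oxygen, both present in 26 and both leaving with Brønsted acid in one operation. The tert-butyl group follows from the key step, in which O7 arrives as the alkoxy group of a vinyl ether. It is the alkyl group that survives organolithium reagents yet leaves under conditions that spare the three methyl ethers. The C3–O bond is cut next, giving flavone 23. An Algar–Flynn–Oyamada closure would make O1–C2 and C3–O together, but a methoxy group at C5 is known to divert it to five-membered-ring products. The forward step must oxidise C3 only; deprotonation of the one vinylic C–H next to the carbonyl, boration and peroxide oxidation does this.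

**Ring C.** Flavone 23 is opened at O1–C2 to 1,3-diketone 21, and 21 is cut between C2 and C3 into acetophenone 12 and methyl ester 20. O-Acylation followed by Baker–Venkataraman shift would make the same C2–C3 bond intramolecularly, but the direct crossed Claisen condensation saves two steps; the longer sequence is held in reserve. The two precursors are single arenes of similar size, so the route is convergent here. The forward reactions must acylate the dianion of 12 on carbon and dehydrate 21 under acid mild enough for the aryl tert-butyl ether.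

**Ring B and the chain.** Ester 20 is cut at the aryl–CH2 bond into commercial bromide 18 and terminal alkene 17, to be joined by hydroboration and B-alkyl Suzuki–Miyaura coupling. An aryl–alkyne cut would cost a hydrogenation step, and a CH2–CH2 cut would need a benzylic organometallic of 18. Alkene 17 goes back through aldehyde 16, alcohol 15 and silyl ether 14 to methyl (R)-3-hydroxy-2-methylpropanoate 13. The ester carbon of 13 becomes the chain CH2 and the hydroxymethyl group becomes the terminal CH2OH, so the (R) ester gives the (S) chain through the change in CIP priorities alone. The only demand is that 16 is olefinated before it can enolise.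

**Ring A (key disconnection).** Acetophenone 12 is the hydrolysis product of enol ether 11. Phenol 11 is cut at the C8–C8a bond (flavone numbering), which leads back to cyclobutenone 8 by thermal ring expansion. Acylation of a preformed arene would leave the O7 differentiation unsolved; this cut fixes all five substituents by connectivity. The precursor 8 contains no arene and is assembled from two simple building blocks. The forward reaction needs conrotatory opening with the alkenyl arm turning inward and a six-electron closure of the resulting dienylketene.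

**The cyclobutenone.** Compound 8 is cut at the bond from the quaternary carbon to its alkenyl group and at the O–CH3 bond. This gives dione 6 and 1-tert-butoxyethenyllithium 2, with alkoxide 7 as the species that is methylated. The addition must go to the carbonyl next to the methoxy-bearing carbon, not to the vinylogous ester carbonyl. Dione 6 comes from dimethyl squarate 3 and the same organolithium 2 by addition and 1,3-carbonyl transposition. Reagent 2 is cut at its C–Li bond to tert-butyl vinyl ether 1; it is made as a solution in a step of its own and serves twice. The first copy is only a masked acetyl group, the second fixes the O7 protecting group.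

## Roads not taken

Alternative 1: Ring C is cut at the C2=C3 double bond. In the forward step phosphonium bromide A1 is deprotonated by mild base and, on warming, olefinates its own aryl ester carbonyl to give flavone A2.
- Merits: the closure is neutral, so acid-labile groups are safe, and the benzyl groups of A2 leave by hydrogenolysis.
- Weak points: A1 needs α-bromination of an electron-rich acetophenone whose C8 position is free and activated, then phosphine displacement and esterification. Ester carbonyls are poor Wittig acceptors. A2 still lacks the C3 hydroxyl. The ring A ketone with O7 already differentiated is presupposed.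
- Comparison: in protecting-group tolerance of the ring C closure this road is better than the chosen one, whose acid dehydration (step 12) is a weak step. The chosen plan sets against it a two-step union of the arenes and a de novo ring A.

Alternative 2: Ring C is cut at C3–C4. A triazolium-derived carbene with weak base converts dialdehyde A3 into cyclic acyloin A4 by intramolecular crossed benzoin reaction.
- Merits: the C3 oxygen arrives with ring closure under near-neutral conditions, and no organolithium touches the assembled skeleton. In this respect it is better than the chosen plan.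
- Weak points: A3 contains an α-aryl-α-aryloxy acetaldehyde, which is enolisable and oxidation-prone. Its aromatic aldehyde is electron-rich and flanked on both sides, so the carbene may add to the aliphatic aldehyde and give the regioisomeric ketol. A4 is at the dihydroflavonol level and needs a dehydrogenation. Ring A is again presupposed.
- Comparison: the step count after ring closure is equal (dehydrogenation there, hydroxylation here). The chosen plan sets stable intermediates 12 and 20 and its ring A construction against it.

Alternative 3: Ring A is cut at C8a–O and C4a–C4. Fluoride releases aryne A6 from silyl triflate A5. Benzyloxyacetic acid A7 adds its oxygen at C8a, directed by the C5 methoxy group, and the acyl group migrates to C4a to give hydroxy ketone A8.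
- Merits: two ring A bonds form in one operation with predictable regiochemistry, and the C3 oxygen is carried in the acyl group, so no late hydroxylation is needed. In that respect this road is better.
- Weak points: A5 is a hexasubstituted benzene with three differentiated oxygens, so the substitution problem is moved back, not solved. Acyl migration competes with simple O-arylation. A8 still needs aroylation, acyl shift, cyclisation and hydrogenolysis.
- Comparison: the chosen plan sets against it a ring A built from squarate in three steps (plus the preparation of one organolithium reagent) with every oxygen placed by connectivity.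

Key step: step 4

Assumption: tert-butyl vinyl ether is taken to undergo α-lithiation with t-BuLi in THF in the same way as methyl and ethyl vinyl ether.

## Route

Step 1
Reactants: 1 tert-butyl vinyl ether
Product: 2 1-tert-butoxyethenyllithium (THF solution, titrated and used at once)
Conditions: t-BuLi (pentane), THF, −78 → 0 °C; recool to −78 °C
Reagents that add atoms: tert-butyllithium, [Li]C(C)(C)C
Why: Oxygen-directed α-deprotonation of the vinyl ether (vinylic lithiation, as known for methyl and ethyl vinyl ether) gives the acyl-anion equivalent. The solution is not stored: this step is run once before step 2 and again before step 3.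

Step 2
Reactants: 3 dimethyl squarate; 2 1-tert-butoxyethenyllithium
Product: 6 3-(1-tert-butoxyethenyl)-4-methoxycyclobut-3-ene-1,2-dione, via lithium alkoxide adduct 4 (not isolated), via adduct trifluoroacetate 5 (not isolated)
Conditions: 3, THF, −78 °C; add 2 (THF solution from step 1); (CF3CO)2O, −78 °C; aq NaHCO3
Reagents that add atoms: water, O
Why: 1,2-Addition of the alkenyllithium to one squarate carbonyl gives alkoxide 4; O-trifluoroacetylation to 5, ionisation to the methoxy-stabilised cyclobutenyl cation and hydration on quench with loss of methanol complete the 1,3-carbonyl transposition (the known route from squarate esters to 3-substituted 4-alkoxycyclobutenediones). The new carbonyl oxygen comes from the aqueous quench; the acylation is done on the lithium alkoxide and the quench is buffered, so no free acid should meet the enol ether.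

Step 3
Reactants: 6 3-(1-tert-butoxyethenyl)-4-methoxycyclobut-3-ene-1,2-dione; 2 1-tert-butoxyethenyllithium
Product: 8 2,4-bis(1-tert-butoxyethenyl)-3,4-dimethoxycyclobut-2-en-1-one (racemic), via lithium alkoxide 7 (not isolated)
Conditions: 6, THF, −78 °C; add 2 (fresh THF solution from step 1); MeOTf, −78 → 0 °C
Reagents that add atoms: methyl trifluoromethanesulfonate, COS(=O)(=O)C(F)(F)F
Why: The carbonyl next to the methoxy-bearing carbon is a plain enone carbonyl while the other is a vinylogous ester, so the organolithium should add at the former (established regiochemistry for 3-alkoxycyclobutenediones). The tertiary lithium alkoxide is O-methylated in situ (Williamson-type alkylation); the quaternary centre is racemic and vanishes on aromatisation.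

Step 4
Reactants: 8 2,4-bis(1-tert-butoxyethenyl)-3,4-dimethoxycyclobut-2-en-1-one
Product: 11 5-tert-butoxy-2-(1-tert-butoxyethenyl)-3,4-dimethoxyphenol, via dienylketene 9 (not isolated), via cyclohexadienone 10 (not isolated)
Conditions: toluene (dilute, degassed), 110 °C
Reagents that add atoms: none
Why: Heating opens the cyclobutenone by conrotatory four-electron ring opening at the bond between the carbonyl and the quaternary carbon, giving dienylketene 9. A disrotatory six-electron electrocyclisation then joins the vinyl CH2 terminus to the ketene carbon (the C8–C8a bond), closing ring A as cyclohexadienone 10, which enolises irreversibly to phenol 11. The closest known reaction type is the thermal ring expansion of squarate-derived 4-alkenyl-4-alkoxycyclobutenones to phenols (Moore rearrangement). No stereocentre is formed. The step needs torquoselectivity: the alkenyl arm must rotate inward, which the strong outward preference of the 4-methoxy donor secures. Regiochemistry needs no control, since the carbonyl carbon becomes C8a–OH, the quaternary carbon C6–OMe, the squarate carbon C5–OMe and the two enol ethers become C7–O-tert-butyl and the masked acetyl group. Any 12 formed by loss of isobutene from 11 in the hot solution is the product of the next step.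

Step 5
Reactants: 11 5-tert-butoxy-2-(1-tert-butoxyethenyl)-3,4-dimethoxyphenol
Product: 12 1-(4-tert-butoxy-6-hydroxy-2,3-dimethoxyphenyl)ethan-1-one
Conditions: (CO2H)2, THF/H2O, 0 °C → rt
Reagents that add atoms: water, O
Why: Enol ether hydrolysis (C-protonation, hemiketal collapse) is far faster in dilute acid than cleavage of an aryl tert-butyl ether, so the acetyl group should be released with the O-tert-butyl group intact.

Step 6
Reactants: 13 methyl (2R)-3-hydroxy-2-methylpropanoate
Product: 14 methyl (2R)-3-[(tert-butyldimethylsilyl)oxy]-2-methylpropanoate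
Conditions: TBSCl, imidazole, CH2Cl2, 0 °C → rt
Reagents that add atoms: tert-butyldimethylsilyl chloride, CC(C)(C)[Si](C)(C)Cl
Why: Standard silylation of a primary alcohol; the stereocentre is not touched.

Step 7
Reactants: 14 methyl (2R)-3-[(tert-butyldimethylsilyl)oxy]-2-methylpropanoate
Product: 15 (2S)-3-[(tert-butyldimethylsilyl)oxy]-2-methylpropan-1-ol
Conditions: i-Bu2AlH, CH2Cl2, −78 → 0 °C; aq KNaC4H4O6
Reagents that add atoms: none
Why: Hydride reduction of the ester to the primary alcohol under non-basic conditions, so the α-stereocentre is not epimerised; the descriptor changes only through CIP priorities.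

Step 8
Reactants: 15 (2S)-3-[(tert-butyldimethylsilyl)oxy]-2-methylpropan-1-ol
Product: 16 (2R)-3-[(tert-butyldimethylsilyl)oxy]-2-methylpropanal
Conditions: (COCl)2, DMSO, CH2Cl2, −78 °C; Et3N, −78 → 0 °C
Reagents that add atoms: none
Why: Swern oxidation; low temperature and immediate use of the crude aldehyde should limit enolisation at the α-branched carbon.

Step 9
Reactants: 16 (2R)-3-[(tert-butyldimethylsilyl)oxy]-2-methylpropanal
Product: 17 tert-butyldimethyl{[(2S)-2-methylbut-3-en-1-yl]oxy}silane
Conditions: Ph3PCH3Br, KN(SiMe3)2, THF, 0 °C; then 16, −78 °C → rt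
Reagents that add atoms: methyltriphenylphosphonium bromide, [Br-].C[P+](c1ccccc1)(c1ccccc1)c1ccccc1
Why: Wittig methylenation with the non-stabilised ylide is fast at low temperature, so the aldehyde should be consumed before it epimerises.

Step 10
Reactants: 17 tert-butyldimethyl{[(2S)-2-methylbut-3-en-1-yl]oxy}silane; 18 methyl 3-bromo-4-methoxybenzoate
Product: 20 methyl 3-[(3S)-4-[(tert-butyldimethylsilyl)oxy]-3-methylbutyl]-4-methoxybenzoate, via B-alkyl-9-BBN 19 (not isolated)
Conditions: 9-BBN, THF, 0 °C → rt; then 18, PdCl2(dppf), K3PO4, DMF/H2O, 60 °C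
Reagents that add atoms: none
Why: Anti-Markovnikov hydroboration followed by B-alkyl Suzuki–Miyaura coupling with the aryl bromide; the divalent palladium precatalyst PdCl2(dppf) is reduced in the flask to the zerovalent palladium catalyst. The stereocentre is one carbon away from the reacting sites and is untouched.

Step 11
Reactants: 12 1-(4-tert-butoxy-6-hydroxy-2,3-dimethoxyphenyl)ethan-1-one; 20 methyl 3-[(3S)-4-[(tert-butyldimethylsilyl)oxy]-3-methylbutyl]-4-methoxybenzoate
Product: 21 1-(4-tert-butoxy-6-hydroxy-2,3-dimethoxyphenyl)-3-{3-[(3S)-4-[(tert-butyldimethylsilyl)oxy]-3-methylbutyl]-4-methoxyphenyl}propane-1,3-dione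
Conditions: LiN(SiMe3)2 (excess), THF, −78 → 0 °C; then 20, rt → 50 °C; aq NH4Cl
Reagents that add atoms: none
Why: Crossed Claisen condensation: the phenoxide–enolate dianion of the o-hydroxyacetophenone attacks the non-enolisable benzoate on carbon, and excess base drives the equilibrium by deprotonating the diketone.

Step 12
Reactants: 21 1-(4-tert-butoxy-6-hydroxy-2,3-dimethoxyphenyl)-3-{3-[(3S)-4-[(tert-butyldimethylsilyl)oxy]-3-methylbutyl]-4-methoxyphenyl}propane-1,3-dione
Product: 23 7-tert-butoxy-2-{3-[(3S)-4-[(tert-butyldimethylsilyl)oxy]-3-methylbutyl]-4-methoxyphenyl}-5,6-dimethoxy-4H-chromen-4-one, via 2-hydroxyflavanone 22 (not isolated)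
Conditions: CSA (10 mol %), 4 Å MS, CH2Cl2, 0 °C → rt
Reagents that add atoms: none
Why: Acid-catalysed cyclodehydration of an o-hydroxyaryl 1,3-diketone: 6-exo-trig hemiketal formation, then loss of water through a C2 cation stabilised by O1 and the para-methoxyaryl ring. Catalytic sulfonic acid in an alcohol-free medium should ionise this hemiketal well before it forms a tert-butyl cation from the deactivated aryl ether or cleaves the silyl ether.

Step 13
Reactants: 23 7-tert-butoxy-2-{3-[(3S)-4-[(tert-butyldimethylsilyl)oxy]-3-methylbutyl]-4-methoxyphenyl}-5,6-dimethoxy-4H-chromen-4-one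
Product: 26 7-tert-butoxy-2-{3-[(3S)-4-[(tert-butyldimethylsilyl)oxy]-3-methylbutyl]-4-methoxyphenyl}-3-hydroxy-5,6-dimethoxy-4H-chromen-4-one, via 3-lithioflavone 24 (not isolated), via flavon-3-yl dimethyl boronate 25 (not isolated)
Conditions: LiN(i-Pr)2, THF, −78 °C; B(OMe)3, −78 → 0 °C; AcOH, 30% H2O2, 0 °C → rt
Reagents that add atoms: hydrogen peroxide, OO
Why: Flavones are deprotonated at C3 by lithium amide bases at low temperature; borate trapping and peroxide oxidation of the C–B bond convert the vinyl anion into the C3 hydroxyl without a basic oxidative medium.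

Step 14
Reactants: 26 7-tert-butoxy-2-{3-[(3S)-4-[(tert-butyldimethylsilyl)oxy]-3-methylbutyl]-4-methoxyphenyl}-3-hydroxy-5,6-dimethoxy-4H-chromen-4-one
Product: 27 3,7-dihydroxy-2-{3-[(3S)-4-hydroxy-3-methylbutyl]-4-methoxyphenyl}-5,6-dimethoxy-4H-chromen-4-one
Conditions: CF3CO2H/CH2Cl2/H2O, 0 °C → rt; then NaHCO3, aq MeOH
Reagents that add atoms: none
Why: Acidolysis removes the aryl tert-butyl ether (loss of isobutene) and the primary silyl ether together, while methyl ethers and the flavonol are inert; the bicarbonate–methanol work-up cleaves any trifluoroacetate of the primary alcohol.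

## Compound list

1 | tert-butyl vinyl ether | C=COC(C)(C)C | starting material
2 | 1-tert-butoxyethenyllithium | [Li]C(=C)OC(C)(C)C | intermediate
3 | dimethyl squarate (3,4-dimethoxycyclobut-3-ene-1,2-dione) | COC1=C(OC)C(=O)C1=O | starting material
4 | lithium 1-(1-tert-butoxyethenyl)-2,3-dimethoxy-4-oxocyclobut-2-en-1-olate (racemic) | [Li+].[O-]C1(C(=C)OC(C)(C)C)C(OC)=C(OC)C1=O | intermediate
5 | 1-(1-tert-butoxyethenyl)-2,3-dimethoxy-4-oxocyclobut-2-en-1-yl trifluoroacetate (racemic) | COC1=C(OC)C(OC(=O)C(F)(F)F)(C(=C)OC(C)(C)C)C1=O | intermediate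
6 | 3-(1-tert-butoxyethenyl)-4-methoxycyclobut-3-ene-1,2-dione | COC1=C(C(=C)OC(C)(C)C)C(=O)C1=O | intermediate
7 | lithium 1,3-bis(1-tert-butoxyethenyl)-2-methoxy-4-oxocyclobut-2-en-1-olate (racemic) | [Li+].[O-]C1(C(=C)OC(C)(C)C)C(OC)=C(C(=C)OC(C)(C)C)C1=O | intermediate
8 | 2,4-bis(1-tert-butoxyethenyl)-3,4-dimethoxycyclobut-2-en-1-one (racemic) | O=C1C(C(=C)OC(C)(C)C)=C(OC)C1(OC)C(=C)OC(C)(C)C | intermediate
9 | dienylketene (3Z)-5-tert-butoxy-2-(1-tert-butoxyethenyl)-3,4-dimethoxyhexa-1,3,5-trien-1-one | O=C=C(C(=C)OC(C)(C)C)/C(OC)=C(OC)\C(=C)OC(C)(C)C | intermediate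
10 | 5-tert-butoxy-2-(1-tert-butoxyethenyl)-3,4-dimethoxycyclohexa-2,4-dien-1-one | O=C1CC(OC(C)(C)C)=C(OC)C(OC)=C1C(=C)OC(C)(C)C | intermediate
11 | 5-tert-butoxy-2-(1-tert-butoxyethenyl)-3,4-dimethoxyphenol | Oc1cc(OC(C)(C)C)c(OC)c(OC)c1C(=C)OC(C)(C)C | intermediate
12 | 1-(4-tert-butoxy-6-hydroxy-2,3-dimethoxyphenyl)ethan-1-one | CC(=O)c1c(O)cc(OC(C)(C)C)c(OC)c1OC | intermediate
13 | methyl (2R)-3-hydroxy-2-methylpropanoate | COC(=O)[C@H](C)CO | starting material
14 | methyl (2R)-3-[(tert-butyldimethylsilyl)oxy]-2-methylpropanoate | COC(=O)[C@H](C)CO[Si](C)(C)C(C)(C)C | intermediate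
15 | (2S)-3-[(tert-butyldimethylsilyl)oxy]-2-methylpropan-1-ol | OC[C@H](C)CO[Si](C)(C)C(C)(C)C | intermediate
16 | (2R)-3-[(tert-butyldimethylsilyl)oxy]-2-methylpropanal | O=C[C@H](C)CO[Si](C)(C)C(C)(C)C | intermediate
17 | tert-butyldimethyl{[(2S)-2-methylbut-3-en-1-yl]oxy}silane | C=C[C@H](C)CO[Si](C)(C)C(C)(C)C | intermediate
18 | methyl 3-bromo-4-methoxybenzoate | COC(=O)c1ccc(OC)c(Br)c1 | starting material
19 | 9-[(3S)-4-[(tert-butyldimethylsilyl)oxy]-3-methylbutyl]-9-borabicyclo[3.3.1]nonane | B1(CC[C@H](C)CO[Si](C)(C)C(C)(C)C)C2CCCC1CCC2 | intermediate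
20 | methyl 3-[(3S)-4-[(tert-butyldimethylsilyl)oxy]-3-methylbutyl]-4-methoxybenzoate | COC(=O)c1ccc(OC)c(CC[C@H](C)CO[Si](C)(C)C(C)(C)C)c1 | intermediate
21 | 1-(4-tert-butoxy-6-hydroxy-2,3-dimethoxyphenyl)-3-{3-[(3S)-4-[(tert-butyldimethylsilyl)oxy]-3-methylbutyl]-4-methoxyphenyl}propane-1,3-dione | COc1ccc(C(=O)CC(=O)c2c(O)cc(OC(C)(C)C)c(OC)c2OC)cc1CC[C@H](C)CO[Si](C)(C)C(C)(C)C | intermediate
22 | 7-tert-butoxy-2-{3-[(3S)-4-[(tert-butyldimethylsilyl)oxy]-3-methylbutyl]-4-methoxyphenyl}-2-hydroxy-5,6-dimethoxychroman-4-one (both C2 epimers) | COc1ccc(C2(O)CC(=O)c3c(OC)c(OC)c(OC(C)(C)C)cc3O2)cc1CC[C@H](C)CO[Si](C)(C)C(C)(C)C | intermediate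
23 | 7-tert-butoxy-2-{3-[(3S)-4-[(tert-butyldimethylsilyl)oxy]-3-methylbutyl]-4-methoxyphenyl}-5,6-dimethoxy-4H-chromen-4-one | COc1ccc(-c2cc(=O)c3c(OC)c(OC)c(OC(C)(C)C)cc3o2)cc1CC[C@H](C)CO[Si](C)(C)C(C)(C)C | intermediate
24 | 3-lithio derivative of 23 | COc1ccc(-c2oc3cc(OC(C)(C)C)c(OC)c(OC)c3c(=O)c2[Li])cc1CC[C@H](C)CO[Si](C)(C)C(C)(C)C | intermediate
25 | dimethyl (7-tert-butoxy-2-{3-[(3S)-4-[(tert-butyldimethylsilyl)oxy]-3-methylbutyl]-4-methoxyphenyl}-5,6-dimethoxy-4-oxo-4H-chromen-3-yl)boronate | COB(OC)c1c(-c2ccc(OC)c(CC[C@H](C)CO[Si](C)(C)C(C)(C)C)c2)oc2cc(OC(C)(C)C)c(OC)c(OC)c2c1=O | intermediate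
26 | 7-tert-butoxy-2-{3-[(3S)-4-[(tert-butyldimethylsilyl)oxy]-3-methylbutyl]-4-methoxyphenyl}-3-hydroxy-5,6-dimethoxy-4H-chromen-4-one | COc1ccc(-c2oc3cc(OC(C)(C)C)c(OC)c(OC)c3c(=O)c2O)cc1CC[C@H](C)CO[Si](C)(C)C(C)(C)C | intermediate
27 | 3,7-dihydroxy-2-{3-[(3S)-4-hydroxy-3-methylbutyl]-4-methoxyphenyl}-5,6-dimethoxy-4H-chromen-4-one | COc1ccc(-c2oc3cc(O)c(OC)c(OC)c3c(=O)c2O)cc1CC[C@H](C)CO | target

## Step count and risks

Total: 14 steps (step 1 is run twice, once for each use of 2). Longest linear sequence: 9 steps, either steps 6–10 then 11–14 from 13, or steps 1–5 then 11–14 from 1. The two branches join at step 11.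

**Step 4 (key step).** The dienylketene or the enol ethers may be consumed by intermolecular pathways (ketene dimerisation, acid-catalysed addition of the new phenol to enol ethers), or isobutene may be lost from the alkenyl arm before ring opening, because two acid- and heat-sensitive enol ethers are held at 110 °C. The fallback uses the free tertiary alcohol, the parent substrate class of this ring expansion, and installs the C6 methyl ether after aromatisation; it also takes the methyl triflate quench of step 3 off the critical path. It sets out from 6. Addition of 2 and quench with aq NH4Cl should give 2,4-bis(1-tert-butoxyethenyl)-4-hydroxy-3-methoxycyclobut-2-en-1-one F1. Heating in benzene or toluene should give the hydroquinone 5-tert-butoxy-2-(1-tert-butoxyethenyl)-3-methoxybenzene-1,4-diol F2, handled under argon. Aqueous oxalic acid should give 1-(4-tert-butoxy-3,6-dihydroxy-2-methoxyphenyl)ethan-1-one F3. MeI and K2CO3 in acetone should methylate only the hydroxyl that is not hydrogen-bonded to the acetyl group, and the route is rejoined at 12.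

**Step 12.** The tert-butyl ether (and with it the silyl ether) may be lost during dehydration, because the rate gap between hemiketal ionisation and tert-butyl cation formation may be too small. The fallback gives up both groups on purpose and re-protects. It sets out from 21. CF3CO2H/CH2Cl2/H2O should give 7-hydroxy-2-{3-[(3S)-4-hydroxy-3-methylbutyl]-4-methoxyphenyl}-5,6-dimethoxy-4H-chromen-4-one F4. TBSCl and imidazole in DMF should give the bis-silyl ether 7-[(tert-butyldimethylsilyl)oxy]-2-{3-[(3S)-4-[(tert-butyldimethylsilyl)oxy]-3-methylbutyl]-4-methoxyphenyl}-5,6-dimethoxy-4H-chromen-4-one F5. The C3 lithiation–boration–oxidation of step 13 should give its 3-hydroxy derivative F6. Bu4NF buffered with AcOH removes both silyl groups and the route is rejoined at 27.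

**Step 11.** The enolate may attack the electron-rich para-methoxybenzoate too slowly, so that proton transfer returns 12 and 20 unchanged. The fallback makes the same C2–C3 bond intramolecularly. It sets out from 20. LiOH in THF/MeOH/H2O should give 3-[(3S)-4-[(tert-butyldimethylsilyl)oxy]-3-methylbutyl]-4-methoxybenzoic acid F7. Carbodiimide coupling (EDC, DMAP) with 12 should give the aryl ester 2-acetyl-5-tert-butoxy-3,4-dimethoxyphenyl 3-[(3S)-4-[(tert-butyldimethylsilyl)oxy]-3-methylbutyl]-4-methoxybenzoate F8. KOt-Bu in THF induces the Baker–Venkataraman acyl shift and the route is rejoined at 21.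

**Step 13.** Lithiation at C3 may be incomplete or unselective (amide addition to the pyranone, benzylic deprotonation), or the boronate may be protonated off before oxidation. The fallback replaces anion chemistry by electrophilic oxidation. It sets out from 23. Dimethyldioxirane in acetone should give the 2,3-epoxide 7-tert-butoxy-2-{3-[(3S)-4-[(tert-butyldimethylsilyl)oxy]-3-methylbutyl]-4-methoxyphenyl}-2,3-epoxy-5,6-dimethoxychroman-4-one F9. A trace of sulfonic acid or silica isomerises it to the 3-hydroxyflavone and the route is rejoined at 26.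

## Further compounds

F1 | step 4 | 2,4-bis(1-tert-butoxyethenyl)-4-hydroxy-3-methoxycyclobut-2-en-1-one (racemic) | O=C1C(C(=C)OC(C)(C)C)=C(OC)C1(O)C(=C)OC(C)(C)C
F2 | step 4 | 5-tert-butoxy-2-(1-tert-butoxyethenyl)-3-methoxybenzene-1,4-diol | Oc1cc(OC(C)(C)C)c(O)c(OC)c1C(=C)OC(C)(C)C
F3 | step 4 | 1-(4-tert-butoxy-3,6-dihydroxy-2-methoxyphenyl)ethan-1-one | CC(=O)c1c(O)cc(OC(C)(C)C)c(O)c1OC
F4 | step 12 | 7-hydroxy-2-{3-[(3S)-4-hydroxy-3-methylbutyl]-4-methoxyphenyl}-5,6-dimethoxy-4H-chromen-4-one | COc1ccc(-c2cc(=O)c3c(OC)c(OC)c(O)cc3o2)cc1CC[C@H](C)CO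
F5 | step 12 | 7-[(tert-butyldimethylsilyl)oxy]-2-{3-[(3S)-4-[(tert-butyldimethylsilyl)oxy]-3-methylbutyl]-4-methoxyphenyl}-5,6-dimethoxy-4H-chromen-4-one | COc1ccc(-c2cc(=O)c3c(OC)c(OC)c(O[Si](C)(C)C(C)(C)C)cc3o2)cc1CC[C@H](C)CO[Si](C)(C)C(C)(C)C
F6 | step 12 | 7-[(tert-butyldimethylsilyl)oxy]-2-{3-[(3S)-4-[(tert-butyldimethylsilyl)oxy]-3-methylbutyl]-4-methoxyphenyl}-3-hydroxy-5,6-dimethoxy-4H-chromen-4-one | COc1ccc(-c2oc3cc(O[Si](C)(C)C(C)(C)C)c(OC)c(OC)c3c(=O)c2O)cc1CC[C@H](C)CO[Si](C)(C)C(C)(C)C
F7 | step 11 | 3-[(3S)-4-[(tert-butyldimethylsilyl)oxy]-3-methylbutyl]-4-methoxybenzoic acid | COc1ccc(C(=O)O)cc1CC[C@H](C)CO[Si](C)(C)C(C)(C)C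
F8 | step 11 | 2-acetyl-5-tert-butoxy-3,4-dimethoxyphenyl 3-[(3S)-4-[(tert-butyldimethylsilyl)oxy]-3-methylbutyl]-4-methoxybenzoate | COc1ccc(C(=O)Oc2cc(OC(C)(C)C)c(OC)c(OC)c2C(C)=O)cc1CC[C@H](C)CO[Si](C)(C)C(C)(C)C
F9 | step 13 | 7-tert-butoxy-2-{3-[(3S)-4-[(tert-butyldimethylsilyl)oxy]-3-methylbutyl]-4-methoxyphenyl}-2,3-epoxy-5,6-dimethoxychroman-4-one (both epoxide faces) | COc1ccc(C23OC2C(=O)c2c(OC)c(OC)c(OC(C)(C)C)cc2O3)cc1CC[C@H](C)CO[Si](C)(C)C(C)(C)C
A1 | alternative 1 | {2-[4-(benzyloxy)-2-({3-[(3S)-4-(benzyloxy)-3-methylbutyl]-4-methoxybenzoyl}oxy)-5,6-dimethoxyphenyl]-2-oxoethyl}triphenylphosphonium bromide | [Br-].COc1ccc(C(=O)Oc2cc(OCc3ccccc3)c(OC)c(OC)c2C(=O)C[P+](c2ccccc2)(c2ccccc2)c2ccccc2)cc1CC[C@H](C)COCc1ccccc1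
A2 | alternative 1 | 7-(benzyloxy)-2-{3-[(3S)-4-(benzyloxy)-3-methylbutyl]-4-methoxyphenyl}-5,6-dimethoxy-4H-chromen-4-one | COc1ccc(-c2cc(=O)c3c(OC)c(OC)c(OCc4ccccc4)cc3o2)cc1CC[C@H](C)COCc1ccccc1
A3 | alternative 2 | 2-{3-[(3S)-4-[(tert-butyldimethylsilyl)oxy]-3-methylbutyl]-4-methoxyphenyl}-2-{2-formyl-3,4-dimethoxy-5-[(triisopropylsilyl)oxy]phenoxy}acetaldehyde | O=Cc1c(OC)c(OC)c(O[Si](C(C)C)(C(C)C)C(C)C)cc1OC(C=O)c1ccc(OC)c(CC[C@H](C)CO[Si](C)(C)C(C)(C)C)c1
A4 | alternative 2 | 2-{3-[(3S)-4-[(tert-butyldimethylsilyl)oxy]-3-methylbutyl]-4-methoxyphenyl}-3-hydroxy-5,6-dimethoxy-7-[(triisopropylsilyl)oxy]chroman-4-one (diastereomer mixture at C2 and C3) | O=C1c2c(OC)c(OC)c(O[Si](C(C)C)(C(C)C)C(C)C)cc2OC(c2ccc(OC)c(CC[C@H](C)CO[Si](C)(C)C(C)(C)C)c2)C1O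
A5 | alternative 3 | 5-(benzyloxy)-3,4-dimethoxy-2-(trimethylsilyl)phenyl trifluoromethanesulfonate | COc1c(OC)c(OCc2ccccc2)cc(OS(=O)(=O)C(F)(F)F)c1[Si](C)(C)C
A6 | alternative 3 | 5-(benzyloxy)-3,4-dimethoxybenzyne (aryne between C1 and C2) | COC1=C(OC)C(OCc2ccccc2)=CC#C1
A7 | alternative 3 | benzyloxyacetic acid | OC(=O)COCc1ccccc1
A8 | alternative 3 | 2-(benzyloxy)-1-[4-(benzyloxy)-6-hydroxy-2,3-dimethoxyphenyl]ethan-1-one | COc1c(OC)c(OCc2ccccc2)cc(O)c1C(=O)COCc1ccccc1
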